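**Plan**
- Retrosynthesis: the C17 methylene (Wittig) and the C12 oxygen are cleared first; C12–C13 and C8–C9 are then cut together, which opens ring C and the δ-lactone; the C20–O–C7 ester bond then separates a ring A enal alcohol from a ring D 2,3-dioxocyclopentanecarboxylic acid.
- Enabling feature: C8 lies between the C7 ester carbonyl and the C15 ketone, and C13 is α to the C16 ketone, so ring D is a double carbon nucleophile toward the C9–C11–C12 enal on C10.
- Forward: ring D acid by Claisen/Dieckmann chemistry from diethyl glutarate and diethyl oxalate; ring A by Michael addition, Roskamp homologation and Knoevenagel closure, then C10 and C1 are set; the two fragments are joined as an ester; one base-catalysed operation closes the lactone and ring C; dehydration, hydrogenation, methylenation and desilylation finish.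
- Stereochemistry: C4 comes from a catalytic enantioselective Michael addition. C5 (hydrogenation anti to the tert-butyl ester), C10 (aldol anti to the C6 arm) and C1 (hydroxyl-directed reduction) follow from it in turn. C9, C8 and C13 follow from C10 in the cascade.

Key step: step 23

Remark (convention): ent-kaurane atom numbers are used; α is the face of ring A that carries C20, β the opposite face.
Remark (choices): O6 is carried as a tert-butyldiphenylsilyl ether because it must survive the acid of step 19. The key-step precursor is drawn as the 2,3-dioxo tautomer and should exist mainly as the 2-hydroxy-3-oxocyclopent-1-ene enol. C12 of the cascade product is left undefined because it is removed.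

**Ring D acid (steps 1–5)**

Step 1
Reactants: 1 diethyl glutarate; 2 diethyl oxalate
Product: 4 2-oxoadipic acid, via triethyl oxalylglutarate 3 (not isolated)
Conditions: KOEt (1.0 equiv), Et2O, 0 °C → rt; then 4 M aq. HCl, reflux
Reagents that add atoms: water, O
Why: Crossed Claisen condensation of the non-enolisable oxalate with the glutarate α-carbon should stop at the precipitated potassium enolate of 3 when one equivalent of base is used, and acid hydrolysis with decarboxylation of the oxalyl β-keto acid then gives the α-keto diacid.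

Step 2
Reactants: 4 2-oxoadipic acid
Product: 5 dimethyl 2-oxoadipate
Conditions: MeOH, H2SO4 (cat.), reflux; aqueous work-up
Reagents that add atoms: methanol, CO
Why: Fischer esterification, in which any dimethyl ketal at the keto group is expected to revert on aqueous work-up.

Step 3
Reactants: 5 dimethyl 2-oxoadipate
Product: 6 methyl 2-hydroxy-3-oxocyclopent-1-ene-1-carboxylate
Conditions: KOt-Bu (2.2 equiv), THF, 0 °C → rt, slow addition of 5; then 1 M aq. HCl
Reagents that add atoms: none
Why: Dieckmann condensation in which the ester enolate carbon (C8) attacks the activated oxalyl ester carbonyl (C15) in a 5-exo-trig closure, the same ring closure as the second stage of the classical oxalate–glutarate cyclopentanedione synthesis, driven by the doubly stabilised diosphenolate.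

Step 4
Reactants: 6 methyl 2-hydroxy-3-oxocyclopent-1-ene-1-carboxylate
Product: 7 methyl 3-oxo-2-(prop-2-en-1-yloxy)cyclopent-1-ene-1-carboxylate
Conditions: allyl alcohol (3 equiv), TsOH·H2O (5 mol %), benzene, reflux, Dean–Stark trap
Reagents that add atoms: allyl alcohol, OCC=C
Why: Acid-catalysed enol etherification of a diosphenol, expected to settle under reversible conditions on the C15 oxygen because that isomer keeps the alkene conjugated with both the ester and the C16 ketone.

Step 5
Reactants: 7 methyl 3-oxo-2-(prop-2-en-1-yloxy)cyclopent-1-ene-1-carboxylate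
Product: 8 3-oxo-2-(prop-2-en-1-yloxy)cyclopent-1-ene-1-carboxylic acid
Conditions: Me3SnOH (3 equiv), 1,2-dichloroethane, 70 °C; then 5% aq. HCl wash
Reagents that add atoms: trimethyltin hydroxide, C[Sn](C)(C)O
Why: Neutral ester cleavage by trimethyltin hydroxide, chosen because aqueous hydroxide could displace the allyloxy group of the β-alkoxy enoate by addition–elimination.

**Ring A (steps 6–19)**

Step 6
Reactants: 9 methyl glycolate
Product: 10 methyl 2-[(tert-butyldiphenylsilyl)oxy]acetate
Conditions: TBDPSCl (1.05 equiv), imidazole (2 equiv), DMF, 0 °C → rt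
Reagents that add atoms: tert-butyl(chloro)diphenylsilane, CC(C)(C)[Si](Cl)(c1ccccc1)c1ccccc1
Why: Standard imidazole-mediated silylation of a primary alcohol.

Step 7
Reactants: 10 methyl 2-[(tert-butyldiphenylsilyl)oxy]acetate; 11 tert-butyl propanoate
Product: 12 tert-butyl 4-[(tert-butyldiphenylsilyl)oxy]-2-methyl-3-oxobutanoate
Conditions: LiN(i-Pr)2 (2.2 equiv), 11 (2.2 equiv), THF, −78 °C; then 10, −78 → −20 °C; aq. NH4Cl
Reagents that add atoms: none
Why: Crossed Claisen condensation of the lithium enolate of the tert-butyl ester with the methyl ester, the second equivalent of enolate being consumed by the acidic β-keto ester product.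

Step 8
Reactants: 12 tert-butyl 4-[(tert-butyldiphenylsilyl)oxy]-2-methyl-3-oxobutanoate; 13 acrolein
Product: 14 tert-butyl (2R)-4-[(tert-butyldiphenylsilyl)oxy]-2-methyl-3-oxo-2-(3-oxopropyl)butanoate
Conditions: 13 (3 equiv), 6'-hydroxy-9-O-(9-phenanthryl) cinchona alkaloid catalyst (10 mol %; the quinidine- or quinine-derived pseudo-enantiomer that delivers the R adduct), CH2Cl2, −25 °C
Reagents that add atoms: none
Why: Catalytic enantioselective Michael addition of an α-methyl β-keto ester to acrolein under bifunctional base/hydrogen-bond catalysis, which sets the C4 quaternary centre by differentiating the faces of the catalyst-bound enol.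

Step 9
Reactants: 14 tert-butyl (2R)-4-[(tert-butyldiphenylsilyl)oxy]-2-methyl-3-oxo-2-(3-oxopropyl)butanoate; 15 ethyl diazoacetate
Product: 16 1-tert-butyl 7-ethyl (2R)-2-{[(tert-butyldiphenylsilyl)oxy]acetyl}-2-methyl-5-oxoheptanedioate
Conditions: 15 (1.2 equiv), SnCl2 (10 mol %), CH2Cl2, rt
Reagents that add atoms: none
Why: Roskamp homologation of the aldehyde to a β-keto ester (1,2-hydride shift with loss of dinitrogen), selective for the aldehyde over the hindered ketone.

Step 10
Reactants: 16 1-tert-butyl 7-ethyl (2R)-2-{[(tert-butyldiphenylsilyl)oxy]acetyl}-2-methyl-5-oxoheptanedioate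
Product: 17 1-tert-butyl 3-ethyl (1R)-2-{[(tert-butyldiphenylsilyl)oxy]methyl}-1-methyl-4-oxocyclohex-2-ene-1,3-dicarboxylate
Conditions: pyrrolidine (0.3 equiv), AcOH (0.3 equiv), toluene, 80 °C, 4 Å molecular sieves
Reagents that add atoms: none
Why: Intramolecular Knoevenagel condensation (6-enolexo-exo-trig) of the β-keto ester methylene (C10) onto the C5 ketone closes ring A as the fully substituted enone, the ring-forming half of a Robinson-type annulation.

Step 11
Reactants: 17 1-tert-butyl 3-ethyl (1R)-2-{[(tert-butyldiphenylsilyl)oxy]methyl}-1-methyl-4-oxocyclohex-2-ene-1,3-dicarboxylate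
Product: 18 ring A β-keto ester with C5 set (H5 β and the silyloxymethyl arm α)
Conditions: H2 (1 atm), 10% Pd/C, EtOAc, rt
Reagents that add atoms: none
Why: Heterogeneous hydrogenation of the doubly activated C5=C10 alkene from the face opposite the bulky tert-butyl ester on the adjacent quaternary C4 should set C5 with H5 β and the C6 arm α (cis to C19), while C10 stays epimerisable.

Step 12
Reactants: 18 ring A β-keto ester
Product: 19 ring A 10-hydroxymethyl β-keto ester (C9 hydroxymethyl β and C20 ethyl ester α)
Conditions: 37% aq. CH2O (5 equiv), KHCO3 (0.3 equiv), THF, 0 °C → rt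
Reagents that add atoms: formaldehyde, C=O
Why: Aldol hydroxymethylation of the β-keto ester at C10, with formaldehyde entering anti to the neighbouring pseudo-axial C6 arm so that the new CH2OH (C9) is β and the ester (C20) is α.

Step 13
Reactants: 19 ring A 10-hydroxymethyl β-keto ester
Product: 20 ring A 1α-hydroxy diol ester
Conditions: Me4NBH(OAc)3 (5 equiv), MeCN/AcOH (1:1), −30 → 0 °C
Reagents that add atoms: none
Why: Evans–Saksena reduction, in which the C9 hydroxyl binds the acetoxyborohydride and delivers hydride intramolecularly to the β face of the C1 ketone, giving the 1α-alcohol.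

Step 14
Reactants: 20 ring A 1α-hydroxy diol ester
Product: 22 ring A methyl (E)-acrylate with free 1α-hydroxyl, via ring A aldehyde 21 (not isolated)
Conditions: TEMPO (10 mol %), PhI(OAc)2 (1.2 equiv), CH2Cl2, rt; then Ph3P=CHCO2Me (2 equiv), 40 °C
Reagents that add atoms: methyl (triphenylphosphoranylidene)acetate, COC(=O)C=P(c1ccccc1)(c1ccccc1)c1ccccc1
Why: Oxoammonium oxidation selective for the primary C9 alcohol over the hindered secondary C1 alcohol, followed in the same flask by an E-selective stabilised Wittig reaction so that the retro-aldol-prone β-hydroxy aldehyde is not handled.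

Step 15
Reactants: 22 ring A methyl (E)-acrylate
Product: 23 ring A tetraol (O1 and O12 and O19 and O20 free; O6 silylated)
Conditions: i-Bu2AlH (12 equiv), CH2Cl2/toluene, −78 °C → rt; aq. potassium sodium tartrate
Reagents that add atoms: none
Why: Exhaustive hydride reduction of the three esters, with 1,2-reduction of the enoate to the allylic alcohol, leaving the alkene and the silyl ether.

Step 16
Reactants: 23 ring A tetraol
Product: 24 ring A O1/O20 acetonide diol
Conditions: Me2C(OMe)2 (1.5 equiv), PPTS (5 mol %), CH2Cl2, 0 °C → rt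
Reagents that add atoms: 2,2-dimethoxypropane, COC(C)(C)OC
Why: Transketalisation; only O1 and O20 form a 1,3-diol that can close a six-membered acetonide, which distinguishes C20 from the other two primary alcohols.

Step 17
Reactants: 24 ring A O1/O20 acetonide diol
Product: 25 ring A acetonide (E)-enal with free 19-hydroxyl
Conditions: MnO2 (activated, 20 equiv), CH2Cl2, rt
Reagents that add atoms: none
Why: Allylic oxidation by MnO2, selective for the C12 allylic alcohol over the saturated neopentyl C19 alcohol.

Step 18
Reactants: 25 ring A acetonide (E)-enal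
Product: 26 ring A acetonide (E)-enal 19-acetate
Conditions: Ac2O (1.5 equiv), pyridine, DMAP (5 mol %), CH2Cl2, 0 °C → rt
Reagents that add atoms: acetic anhydride, CC(=O)OC(C)=O
Why: DMAP-catalysed acetylation of the remaining primary alcohol.

Step 19
Reactants: 26 ring A acetonide (E)-enal 19-acetate
Product: 27 ring A enal 1,20-diol 19-acetate
Conditions: AcOH/H2O/THF (3:1:1), 45 °C
Reagents that add atoms: none
Why: Acid hydrolysis of the acetonide, under which the tert-butyldiphenylsilyl ether, the acetate and the enal should persist.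

**Fragment union and cascade (steps 20–23)**

Step 20
Reactants: 27 ring A enal 1,20-diol 19-acetate; 8 3-oxo-2-(prop-2-en-1-yloxy)cyclopent-1-ene-1-carboxylic acid
Product: 29 C20 ester of 27 with acid 8 (1α-hydroxyl free), via mixed anhydride 28 (not isolated)
Conditions: 8 (1.1 equiv), 2,4,6-trichlorobenzoyl chloride (1.1 equiv), Et3N, THF, rt; then 27, DMAP (1.5 equiv), toluene, rt
Reagents that add atoms: 2,4,6-trichlorobenzoyl chloride, O=C(Cl)c1c(Cl)cc(Cl)cc1Cl (its atoms stay only in 28)
Why: Yamaguchi esterification, in which the primary C20 hydroxyl should be acylated in preference to the secondary C1 hydroxyl that is flanked by the quaternary C10.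

Step 21
Reactants: 29 C20 ester with free 1α-hydroxyl
Product: 30 1α,19-diacetate carrying the allyl-protected ring D ester
Conditions: Ac2O (5 equiv), DMAP (0.5 equiv), pyridine, 40 °C
Reagents that add atoms: acetic anhydride, CC(=O)OC(C)=O
Why: Forcing DMAP-catalysed acetylation of the hindered 1α-alcohol, possible here because the ring D enol is masked as its allyl ether.

Step 22
Reactants: 30 1α,19-diacetate carrying the allyl-protected ring D ester
Product: 31 ring A enal ester of 2,3-dioxocyclopentane-1-carboxylic acid (key-step precursor)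
Conditions: Pd(PPh3)4 (5 mol %), p-TolSO2H (1.2 equiv), CH2Cl2, 0 °C → rt
Reagents that add atoms: none
Why: Tsuji–Trost-type deallylation, in which zerovalent palladium ionises the allyl enol ether and the sulfinic acid both traps the allyl group as a sulfone and protonates the diosphenolate, so the neutral precursor is obtained without base.

Step 23
Reactants: 31 ring A enal ester of 2,3-dioxocyclopentane-1-carboxylic acid
Product: 32 tetracyclic 12-hydroxy-15,16-dione 7,20-lactone (12ξ)
Conditions: DBU (0.2 equiv), MeCN (0.01 M), 0 °C → rt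
Reagents that add atoms: none
Why: Proposed new method: DBU deprotonates the enolised β-keto ester of ring D and C8 adds 6-exo-trig to C9 of the tethered (E)-enal, closing the δ-lactone and leaving a C11–C12 aldehyde; the 1,2-dione then enolises toward C13, which attacks C12 in a 6-(enolexo)-exo-trig aldol addition that closes ring C across ring D. The closest known reactions are the base- or amine-mediated domino Michael–aldol annulations of cyclic β-keto esters and cyclic 1,2-diones with enals to bicyclo[3.2.1]octanes; joining donor and acceptor through an ester, as here through C20, has not been shown. C9 is controlled by the spiro C10 centre: in the chair-like transition state the C11 arm of the enal and the bulkier C5 side of ring A lie equatorial on the forming lactone, so C8 bonds to the enal face that leaves H9 on the C5 side. C8 is controlled by the face of the planar ring D enolate that bonds: the small C14 methylene, not the ion-paired C15 oxygen side, should take the axial site next to C1, which places C14 syn to C11, and the other Michael adduct can return by retro-Michael reaction. C13 follows from C8, because C12 can only reach C13 on the ring D face that carries C9, and C12 is left uncontrolled because steps 24 and 25 remove it. The step needs C-attack (not O-attack) of the ambident diosphenolate and a base mild enough for the two acetates and the silyl ether; the 6-exo tether geometry and the bridged 1,2-dione product, which can neither enolise nor dehydrate, are expected to secure this.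

**End game (steps 24–27)**

Step 24
Reactants: 32 tetracyclic 12-hydroxy-15,16-dione
Product: 33 tetracyclic 11-ene-15,16-dione
Conditions: Burgess reagent (methyl N-(triethylammoniosulfonyl)carbamate, 3 equiv), toluene, 70 °C
Reagents that add atoms: none
Why: Burgess dehydration by syn elimination of the C12 sulfamate toward C11, the only direction available because the C13 bridgehead hydrogen cannot be lost (Bredt's rule).

Step 25
Reactants: 33 tetracyclic 11-ene-15,16-dione
Product: 34 tetracyclic saturated 15,16-dione
Conditions: H2 (1 atm), 10% Pd/C, EtOAc, rt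
Reagents that add atoms: none
Why: Catalytic hydrogenation of the cis-disubstituted ring C alkene, which should be much faster than reduction of the non-enolisable 1,2-dione.

Step 26
Reactants: 34 tetracyclic saturated 15,16-dione
Product: 35 O6-silylated target (16-methylene-15-ketone)
Conditions: Ph3PCH3Br (1.3 equiv), KOt-Bu (1.2 equiv), THF, 0 °C; then 34, −78 → 0 °C
Reagents that add atoms: methylenetriphenylphosphorane, C=P(c1ccccc1)(c1ccccc1)c1ccccc1
Why: Wittig mono-methylenation of a non-enolisable bridged 1,2-dione at the less hindered C16 carbonyl (next to the C13 methine) and not at C15 (next to the quaternary C8), as in the known methylenation of camphorquinone at C3, the strained dione reacting faster than the acetates and the lactone at low temperature.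

Step 27
Reactants: 35 O6-silylated target
Product: 36 target CNP0105570.2
Conditions: HF·pyridine, pyridine/THF, 0 °C → rt
Reagents that add atoms: none
Why: Fluoride cleavage of the primary silyl ether under buffered acidic conditions that should spare the acetates, the lactone and the α-methylene ketone.

**Compound list**

1 | diethyl glutarate | CCOC(=O)CCCC(=O)OCC | starting material
2 | diethyl oxalate | CCOC(=O)C(=O)OCC | starting material
3 | triethyl 1-oxobutane-1,2,4-tricarboxylate (triethyl oxalylglutarate) | CCOC(=O)C(=O)C(CCC(=O)OCC)C(=O)OCC | intermediate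
4 | 2-oxohexanedioic acid (2-oxoadipic acid) | OC(=O)C(=O)CCCC(=O)O | intermediate
5 | dimethyl 2-oxohexanedioate | COC(=O)C(=O)CCCC(=O)OC | intermediate
6 | methyl 2-hydroxy-3-oxocyclopent-1-ene-1-carboxylate (enol of methyl 2,3-dioxocyclopentanecarboxylate) | COC(=O)C1=C(O)C(=O)CC1 | intermediate
7 | methyl 3-oxo-2-(prop-2-en-1-yloxy)cyclopent-1-ene-1-carboxylate | COC(=O)C1=C(OCC=C)C(=O)CC1 | intermediate
8 | 3-oxo-2-(prop-2-en-1-yloxy)cyclopent-1-ene-1-carboxylic acid (ring D acid) | OC(=O)C1=C(OCC=C)C(=O)CC1 | intermediate
9 | methyl glycolate | COC(=O)CO | starting material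
10 | methyl 2-[(tert-butyldiphenylsilyl)oxy]acetate | COC(=O)CO[Si](c1ccccc1)(c1ccccc1)C(C)(C)C | intermediate
11 | tert-butyl propanoate | CCC(=O)OC(C)(C)C | starting material
12 | tert-butyl 4-[(tert-butyldiphenylsilyl)oxy]-2-methyl-3-oxobutanoate (racemic, enolisable) | CC(C(=O)OC(C)(C)C)C(=O)CO[Si](c1ccccc1)(c1ccccc1)C(C)(C)C | intermediate
13 | acrolein | C=CC=O | starting material
14 | tert-butyl (2R)-4-[(tert-butyldiphenylsilyl)oxy]-2-methyl-3-oxo-2-(3-oxopropyl)butanoate | O=CCC[C@@](C)(C(=O)OC(C)(C)C)C(=O)CO[Si](c1ccccc1)(c1ccccc1)C(C)(C)C | intermediate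
15 | ethyl diazoacetate | CCOC(=O)C=[N+]=[N-] | starting material
16 | 1-tert-butyl 7-ethyl (2R)-2-{[(tert-butyldiphenylsilyl)oxy]acetyl}-2-methyl-5-oxoheptanedioate | CCOC(=O)CC(=O)CC[C@@](C)(C(=O)OC(C)(C)C)C(=O)CO[Si](c1ccccc1)(c1ccccc1)C(C)(C)C | intermediate
17 | 1-tert-butyl 3-ethyl (1R)-2-{[(tert-butyldiphenylsilyl)oxy]methyl}-1-methyl-4-oxocyclohex-2-ene-1,3-dicarboxylate (ring A enone: C1 ketone, C5=C10 alkene) | CCOC(=O)C1=C(CO[Si](c2ccccc2)(c2ccccc2)C(C)(C)C)[C@](C)(C(=O)OC(C)(C)C)CCC1=O | intermediate
18 | ring A β-keto ester: C1 ketone; C10 H and CO2Et (epimers/enol); C5 H β and CH2OTBDPS α; C4 CH3 β and CO2t-Bu α | CCOC(=O)C1C(=O)CC[C@@](C)(C(=O)OC(C)(C)C)[C@H]1CO[Si](c1ccccc1)(c1ccccc1)C(C)(C)C | intermediate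
19 | ring A 10-hydroxymethyl β-keto ester: C10 CH2OH (C9) β and CO2Et (C20) α; other centres as in 18 | OC[C@]1(C(=O)OCC)C(=O)CC[C@@](C)(C(=O)OC(C)(C)C)[C@H]1CO[Si](c1ccccc1)(c1ccccc1)C(C)(C)C | intermediate
20 | ring A diol ester: as 19 with C1 reduced to the 1α-alcohol | OC[C@]1(C(=O)OCC)[C@@H](O)CC[C@@](C)(C(=O)OC(C)(C)C)[C@H]1CO[Si](c1ccccc1)(c1ccccc1)C(C)(C)C | intermediate
21 | ring A aldehyde: as 20 with C9 oxidised to the formyl group | O=C[C@]1(C(=O)OCC)[C@@H](O)CC[C@@](C)(C(=O)OC(C)(C)C)[C@H]1CO[Si](c1ccccc1)(c1ccccc1)C(C)(C)C | intermediate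
22 | ring A methyl (E)-acrylate: C10 carries (E)-CH=CH–CO2Me (β) and CO2Et (α); 1α-OH free | COC(=O)/C=C/[C@]1(C(=O)OCC)[C@@H](O)CC[C@@](C)(C(=O)OC(C)(C)C)[C@H]1CO[Si](c1ccccc1)(c1ccccc1)C(C)(C)C | intermediate
23 | ring A tetraol: C10 carries (E)-CH=CH–CH2OH (β) and CH2OH (C20, α); 1α-OH; C4 CH3 β and CH2OH (C19) α; C5 CH2OTBDPS α | OC/C=C/[C@]1(CO)[C@@H](O)CC[C@@](C)(CO)[C@H]1CO[Si](c1ccccc1)(c1ccccc1)C(C)(C)C | intermediate
24 | ring A O1/O20 isopropylidene acetal of 23 (O12 and O19 free) | OC/C=C/[C@]12COC(C)(C)O[C@H]1CC[C@@](C)(CO)[C@H]2CO[Si](c1ccccc1)(c1ccccc1)C(C)(C)C | intermediate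
25 | ring A acetonide (E)-enal (C12 aldehyde, O19 free) | O=C/C=C/[C@]12COC(C)(C)O[C@H]1CC[C@@](C)(CO)[C@H]2CO[Si](c1ccccc1)(c1ccccc1)C(C)(C)C | intermediate
26 | ring A acetonide (E)-enal 19-acetate | O=C/C=C/[C@]12COC(C)(C)O[C@H]1CC[C@@](C)(COC(C)=O)[C@H]2CO[Si](c1ccccc1)(c1ccccc1)C(C)(C)C | intermediate
27 | ring A (E)-enal with 1α-OH and C20 OH free, 19-acetate, O6 TBDPS | O=C/C=C/[C@]1(CO)[C@@H](O)CC[C@@](C)(COC(C)=O)[C@H]1CO[Si](c1ccccc1)(c1ccccc1)C(C)(C)C | intermediate
28 | mixed anhydride of 8 with 2,4,6-trichlorobenzoic acid | O=C(OC(=O)c1c(Cl)cc(Cl)cc1Cl)C1=C(OCC=C)C(=O)CC1 | intermediate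
29 | C20 ester of 27 with acid 8 (1α-OH free) | O=C/C=C/[C@]1(COC(=O)C2=C(OCC=C)C(=O)CC2)[C@@H](O)CC[C@@](C)(COC(C)=O)[C@H]1CO[Si](c1ccccc1)(c1ccccc1)C(C)(C)C | intermediate
30 | 1α,19-diacetate of 29 (ring D enol still allyl-protected) | O=C/C=C/[C@]1(COC(=O)C2=C(OCC=C)C(=O)CC2)[C@@H](OC(C)=O)CC[C@@](C)(COC(C)=O)[C@H]1CO[Si](c1ccccc1)(c1ccccc1)C(C)(C)C | intermediate
31 | ring A enal ester of 2,3-dioxocyclopentane-1-carboxylic acid (C8 epimers/enol; key-step precursor) | O=C/C=C/[C@]1(COC(=O)C2CCC(=O)C2=O)[C@@H](OC(C)=O)CC[C@@](C)(COC(C)=O)[C@H]1CO[Si](c1ccccc1)(c1ccccc1)C(C)(C)C | intermediate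
32 | tetracyclic 12ξ-hydroxy-15,16-dione 7,20-lactone; C8, C9, C13 as in the target; 1α,19-diacetate; O6 TBDPS | O=C1C(=O)[C@]23C[C@H]1C(O)C[C@H]2[C@]1(COC3=O)[C@@H](OC(C)=O)CC[C@@](C)(COC(C)=O)[C@H]1CO[Si](c1ccccc1)(c1ccccc1)C(C)(C)C | intermediate
33 | tetracyclic 11-ene-15,16-dione 7,20-lactone | O=C1C(=O)[C@]23C[C@H]1C=C[C@H]2[C@]1(COC3=O)[C@@H](OC(C)=O)CC[C@@](C)(COC(C)=O)[C@H]1CO[Si](c1ccccc1)(c1ccccc1)C(C)(C)C | intermediate
34 | tetracyclic saturated 15,16-dione 7,20-lactone | O=C1C(=O)[C@]23C[C@H]1CC[C@H]2[C@]1(COC3=O)[C@@H](OC(C)=O)CC[C@@](C)(COC(C)=O)[C@H]1CO[Si](c1ccccc1)(c1ccccc1)C(C)(C)C | intermediate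
35 | O6-tert-butyldiphenylsilyl ether of the target | C=C1C(=O)[C@]23C[C@H]1CC[C@H]2[C@]1(COC3=O)[C@@H](OC(C)=O)CC[C@@](C)(COC(C)=O)[C@H]1CO[Si](c1ccccc1)(c1ccccc1)C(C)(C)C | intermediate
36 | CNP0105570.2: 1α,19-diacetoxy-6-hydroxy-15-oxo-6,7-seco-ent-kaur-16-ene 7,20-lactone (faces as defined in the remark) | C=C1C(=O)[C@]23C[C@H]1CC[C@H]2[C@]1(COC3=O)[C@@H](OC(C)=O)CC[C@@](C)(COC(C)=O)[C@H]1CO | target

**Step count**

Total: 27 steps. Longest linear sequence: 22 steps (steps 6–27, from methyl glycolate 9); the ring D branch (steps 1–5) joins at step 20.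

**Steps most likely to fail**

1. Step 23 (labelled). The Michael addition may be slow at the neopentyl-type C9, may add to the wrong enal face or give the wrong C8 epimer, and the aldol closure may stall at the open aldehyde. The fallback separates the two bond formations and uses known reactions. It sets out from 31. Iminium catalysis with a diarylprolinol silyl ether (the enantiomer matched with C10) and benzoic acid in toluene would perform the intramolecular Michael addition of the 1,3-dicarbonyl unit alone, under catalyst control, to give the spiro δ-lactone aldehyde F1. An acid-catalysed intramolecular aldol addition through the C13 enol (TsOH, CH2Cl2) would then close ring C. The fallback returns to the route at 32.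

2. Step 24. The β-hydroxy ketone may open by retro-aldol reaction, the sulfamate may ionise with skeletal rearrangement of the bicyclo[3.2.1]octane, or the hindered carbinol may not react. The fallback replaces elimination and hydrogenation by radical deoxygenation of the Barton–McCombie type. It sets out from 32. 1,1'-Thiocarbonyldiimidazole with DMAP in CH2Cl2 would give the imidazolylthiocarbonyl ester F2. (Me3Si)3SiH and AIBN in toluene at 80 °C would then give the C12 methylene compound. The fallback returns to the route at 34, and step 25 is no longer needed.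

3. Step 26. The basic ylide may attack an acetate or the lactone, may olefinate both carbonyls, or may react at C15. The fallback is a two-stage Peterson olefination. It sets out from 34. Me3SiCH2MgCl with CeCl3 in THF at −78 °C would add to the less hindered C16 ketone to give the β-hydroxysilane F3. Acid-promoted elimination (TsOH cat., CH2Cl2) would then form the exocyclic alkene. The fallback returns to the route at 35.

Further compounds
F1 | step 23 | spiro δ-lactone aldehyde (C8–C9 bond formed, C11–C12 aldehyde free, ring D 15,16-dione) | O=CC[C@@H]1[C@]2(CCC(=O)C2=O)C(=O)OC[C@]13[C@@H](OC(C)=O)CC[C@@](C)(COC(C)=O)[C@H]3CO[Si](c1ccccc1)(c1ccccc1)C(C)(C)C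
F2 | step 24 | 12-O-(imidazol-1-ylthiocarbonyl) derivative of 32 | O=C1C(=O)[C@]23C[C@H]1C(OC(=S)n1ccnc1)C[C@H]2[C@]1(COC3=O)[C@@H](OC(C)=O)CC[C@@](C)(COC(C)=O)[C@H]1CO[Si](c1ccccc1)(c1ccccc1)C(C)(C)C
F3 | step 26 | 16ξ-hydroxy-16-[(trimethylsilyl)methyl] adduct of 34 | C[Si](C)(C)CC1(O)C(=O)[C@]23C[C@H]1CC[C@H]2[C@]1(COC3=O)[C@@H](OC(C)=O)CC[C@@](C)(COC(C)=O)[C@H]1CO[Si](c1ccccc1)(c1ccccc1)C(C)(C)C
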